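**Plan**

- Retrosynthesis: the four phenol O–benzyl bonds and the two acetates go first; both CH2OAc carbons are traced back to a carboxyl on C3 and a vinyl on C4; the C3–C4 bond of the oxolane is then cut (retro-[3,3]) to a nine-membered (Z)-lactone, whose C=C is cut next (metathesis), and last the bis-benzylic C–O bond (allylic etherification).
- Enabling feature: in the oxolane ring, C3 and C4 each carry one exocyclic carbon and are already joined through C2–O1–C5, so a lactone running from the C3 carboxyl carbon through C2, O1 and C5 to an alkene on C5 can fold C3 onto C4 in a [3,3] shift.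
- Forward: a β-hydroxy allyl ester (steps 1–2) and a cinnamyl carbonate (steps 3–5) are joined at oxygen (step 6); the nine-membered lactone closes by metathesis (step 7); the oxolane arises from it by ring contraction (step 8); four steps adjust functional groups.
- Stereochemistry: the carbinol centre comes from asymmetric transfer hydrogenation, the second aryl-bearing centre from ligand control in the iridium etherification, and C3/C4 from the boat transition state formed on the face away from the two aryl groups.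

Key step: step 8

Assumption: the target is meso (mirror plane through O1 and the midpoint of C3–C4), so only the relative configuration of the two aryl-bearing carbons matters. The chiral intermediates are drawn in one enantiomeric series, and the (Sa,Sc,Sc) ligand is assumed to deliver the (S) ether carbon; if its sense is the opposite, the antipodal ligand is used with no other change.

Ar = 3,4-bis(benzyloxy)phenyl in all names; SMILES are written in full in the compound list.

**Route**

Step 1
Reactants: 1 1-Ar-ethan-1-one; 2 diallyl carbonate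
Product: 3 allyl 3-Ar-3-oxopropanoate
Conditions: NaH, THF, reflux; then aq. HCl
Reagents that add atoms: none
Why: Crossed Claisen condensation, in which the ketone enolate is C-acylated by the carbonate and the equilibrium is pulled by deprotonation of the β-keto ester formed.

Step 2
Reactants: 3 allyl 3-Ar-3-oxopropanoate
Product: 4 allyl (3R)-3-Ar-3-hydroxypropanoate
Conditions: RuCl(p-cymene)[(R,R)-TsDPEN] (1 mol %), HCO2H/Et3N (5:2), DMF, 40 °C
Reagents that add atoms: none
Why: Noyori asymmetric transfer hydrogenation of an aryl ketone, in which the Ru–H/N–H pair delivers hydride to the face fixed by the aryl/cymene contact, so the (R,R) catalyst is expected to give the (R) carbinol while the allyl ester and benzyl ethers are left alone.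

Step 3
Reactants: 5 3,4-bis(benzyloxy)benzaldehyde; 6 triethyl phosphonoacetate
Product: 7 ethyl (2E)-3-Ar-prop-2-enoate
Conditions: NaH, THF, 0 °C to rt
Reagents that add atoms: none
Why: Horner–Wadsworth–Emmons olefination of an aromatic aldehyde with a stabilised phosphonate anion, which should give the (E)-enoate.

Step 4
Reactants: 7 ethyl (2E)-3-Ar-prop-2-enoate
Product: 8 (2E)-3-Ar-prop-2-en-1-ol
Conditions: i-Bu2AlH, CH2Cl2, −78 °C; aq. potassium sodium tartrate
Reagents that add atoms: none
Why: 1,2-Reduction of a conjugated ester by an aluminium hydride at low temperature, which leaves the alkene geometry and the benzyl ethers untouched.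

Step 5
Reactants: 8 (2E)-3-Ar-prop-2-en-1-ol
Product: 9 tert-butyl (2E)-3-Ar-prop-2-en-1-yl carbonate
Conditions: Boc2O, DMAP (cat.), CH2Cl2, 0 °C to rt
Reagents that add atoms: di-tert-butyl dicarbonate, CC(C)(C)OC(=O)OC(=O)OC(C)(C)C
Why: DMAP-catalysed O-acylation of a primary allylic alcohol; the tert-butyl carbonate is chosen because the tert-butoxide it releases later is a poor competing nucleophile.

Step 6
Reactants: 4 allyl (3R)-3-Ar-3-hydroxypropanoate; 9 tert-butyl (2E)-3-Ar-prop-2-en-1-yl carbonate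
Product: 12 allyl (3R)-3-Ar-3-{[(1S)-1-Ar-prop-2-en-1-yl]oxy}propanoate, via lithium alkoxide 10 (not isolated), via copper alkoxide 11 (not isolated)
Conditions: LiN(SiMe3)2 (1.0 equiv), THF, −78 °C; CuI, −78 to 0 °C; then 9, [Ir(cod)Cl]2 (2 mol %), (Sa,Sc,Sc)-(1,1'-binaphthalene-2,2'-diyl) N,N-bis(1-phenylethyl)phosphoramidite (4 mol %, pre-activated with n-PrNH2), THF, rt
Reagents that add atoms: lithium bis(trimethylsilyl)amide, [Li]N([Si](C)(C)C)[Si](C)(C)C (lithium in 10 only); copper iodide CuI, [Cu]I (copper in 11 only)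
Why: Iridium-catalysed asymmetric allylic etherification, in which the soft copper alkoxide attacks the substituted terminus of the allyl-iridium intermediate to give the branched ether; the ligand sets the new (S) centre, the (R) carbinol carbon is not touched, and the carbonate ionises far faster than the simple allyl ester.

Step 7
Reactants: 12 allyl (3R)-3-Ar-3-{[(1S)-1-Ar-prop-2-en-1-yl]oxy}propanoate
Product: 13 (4R,6S,7Z)-4,6-di-Ar-1,5-dioxacyclonon-7-en-2-one
Conditions: second-generation Grubbs catalyst RuCl2(=CHPh)(SIMes)(PCy3) (10 mol %), CH2Cl2 (0.001 M), 40 °C, slow addition of 12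
Reagents that add atoms: none
Why: Ring-closing metathesis of two terminal alkenes, driven by loss of ethylene and kept intramolecular by high dilution; a nine-membered ring should accept only the (Z)-alkene.

Step 8
Reactants: 13 (4R,6S,7Z)-4,6-di-Ar-1,5-dioxacyclonon-7-en-2-one
Product: 17 (2R,3R,4S,5S)-2,5-di-Ar-4-ethenyloxolane-3-carboxylic acid, via lithium enolate 14 (not isolated), via silyl ketene acetal 15 (not isolated), via trimethylsilyl ester 16 (not isolated)
Conditions: LiN(SiMe3)2, Me3SiCl/Et3N (premixed), THF, −78 °C; toluene, 80 °C; aq. citric acid, THF, rt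
Reagents that add atoms: lithium bis(trimethylsilyl)amide, [Li]N([Si](C)(C)C)[Si](C)(C)C (lithium in 14 only); chlorotrimethylsilane, C[Si](C)(C)Cl (silyl group in 15 and 16 only)
Why: LiN(SiMe3)2 deprotonates C3 of 13 with Me3SiCl already present, so enolate 14 is O-silylated to ketene acetal 15 before it can expel the β-oxygen O5, and on warming the O–C(OSiMe3)=C unit and the (Z)-alkene undergo a concerted suprafacial [3,3]-sigmatropic shift that joins the ketene-acetal carbon to C7 and breaks the allylic O1–C9 bond, giving silyl ester 16, which mild acid hydrolyses to 17. The closest known reaction type is the Ireland–Claisen (ester enolate Claisen) ring contraction of unsaturated medium and large lactones to cis-2-alkenylcycloalkanecarboxylic acids, applied here to a substrate with an oxygen in the ring that is formed. The oxolane is not closed by a separate cyclisation: four of its five bonds (C3–C2, C2–O1, O1–C5, C5–C4 in product numbering) already lie in the nine-membered ring and the fifth, C3–C4, forms transannularly inside the six-membered pericyclic array, so the mode of closure is a nine-to-five ring contraction. Because both π partners are endocyclic (the ketene acetal with ring oxygen and ring carbon cis, the alkene Z), the array can only be boat-like, and this puts the carboxyl on C3 and the vinyl on C4 cis to each other. The boat is expected to form on the face of the incipient oxolane opposite to the two aryl groups, which are cis to each other and can both stay pseudo-equatorial there, so the new substituents come out trans to the neighbouring aryl groups while C2 and C5 keep the configurations of 13. The step needs silylation to outrun elimination (secured by the internal Me3SiCl quench at −78 °C) and one face to be clearly preferred (secured by the cis relation of the aryl groups set in steps 2 and 6).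

Step 9
Reactants: 17 (2R,3R,4S,5S)-2,5-di-Ar-4-ethenyloxolane-3-carboxylic acid
Product: 19 (2R,3R,4S,5S)-2,5-di-Ar-4-formyloxolane-3-carboxylic acid, via vicinal diol 18 (not isolated)
Conditions: OsO4 (2 mol %), NaIO4, 2,6-lutidine, dioxane/H2O (3:1), rt
Reagents that add atoms: osmium tetroxide, O=[Os](=O)(=O)=O (oxygen carrier); sodium periodate, [Na+].[O-]I(=O)(=O)=O (terminal oxidant)
Why: Lemieux–Johnson oxidation (dihydroxylation, then periodate glycol cleavage) of the only alkene left; the aldehyde, cis to the carboxyl, can rest as its ring tautomer (a cis-fused hydroxy lactone), which should guard C4 against epimerisation.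

Step 10
Reactants: 19 (2R,3R,4S,5S)-2,5-di-Ar-4-formyloxolane-3-carboxylic acid
Product: 20 meso-[(2R,3S,4R,5S)-2,5-di-Ar-oxolane-3,4-diyl]dimethanol
Conditions: LiAlH4, THF, 0 °C to reflux; then H2O, aq. NaOH
Reagents that add atoms: none
Why: Hydride reduction of the aldehyde and the carboxyl group (or of their hydroxy-lactone tautomer) to two primary alcohols with no stereocentre touched, giving the meso diol.

Step 11
Reactants: 20 meso-[(2R,3S,4R,5S)-2,5-di-Ar-oxolane-3,4-diyl]dimethanol
Product: 21 meso-[(2R,3S,4R,5S)-2,5-di-Ar-oxolane-3,4-diyl]bis(methylene) diacetate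
Conditions: Ac2O, pyridine, DMAP (cat.), CH2Cl2, rt
Reagents that add atoms: acetic anhydride, CC(=O)OC(C)=O
Why: Acylation of two unhindered primary alcohols under nucleophilic catalysis.

Step 12
Reactants: 21 meso-[(2R,3S,4R,5S)-2,5-di-Ar-oxolane-3,4-diyl]bis(methylene) diacetate
Product: 22 meso-[(2R,3S,4R,5S)-2,5-bis(3,4-dihydroxyphenyl)oxolane-3,4-diyl]bis(methylene) diacetate (target)
Conditions: H2 (1 atm), Pd/C (10 % Pd), EtOAc, rt, stopped after uptake of four equivalents
Reagents that add atoms: none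
Why: Catalytic hydrogenolysis of the four aryl benzyl ethers, which should cleave faster than the two ring benzylic C–O bonds in a neutral aprotic solvent and leaves the acetates intact.

**Compound list**

1 | 1-[3,4-bis(benzyloxy)phenyl]ethan-1-one | CC(=O)c1ccc(OCc2ccccc2)c(OCc2ccccc2)c1 | starting material
2 | diallyl carbonate | C=CCOC(=O)OCC=C | starting material
3 | allyl 3-[3,4-bis(benzyloxy)phenyl]-3-oxopropanoate | C=CCOC(=O)CC(=O)c1ccc(OCc2ccccc2)c(OCc2ccccc2)c1 | intermediate
4 | allyl (3R)-3-[3,4-bis(benzyloxy)phenyl]-3-hydroxypropanoate | C=CCOC(=O)C[C@@H](O)c1ccc(OCc2ccccc2)c(OCc2ccccc2)c1 | intermediate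
5 | 3,4-bis(benzyloxy)benzaldehyde | O=Cc1ccc(OCc2ccccc2)c(OCc2ccccc2)c1 | starting material
6 | triethyl phosphonoacetate | CCOC(=O)CP(=O)(OCC)OCC | starting material
7 | ethyl (2E)-3-[3,4-bis(benzyloxy)phenyl]prop-2-enoate | CCOC(=O)/C=C/c1ccc(OCc2ccccc2)c(OCc2ccccc2)c1 | intermediate
8 | (2E)-3-[3,4-bis(benzyloxy)phenyl]prop-2-en-1-ol | OC/C=C/c1ccc(OCc2ccccc2)c(OCc2ccccc2)c1 | intermediate
9 | tert-butyl (2E)-3-[3,4-bis(benzyloxy)phenyl]prop-2-en-1-yl carbonate | CC(C)(C)OC(=O)OC/C=C/c1ccc(OCc2ccccc2)c(OCc2ccccc2)c1 | intermediate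
10 | lithium alkoxide of 4 | C=CCOC(=O)C[C@@H](O[Li])c1ccc(OCc2ccccc2)c(OCc2ccccc2)c1 | intermediate (not isolated)
11 | copper alkoxide of 4 (monovalent copper) | C=CCOC(=O)C[C@@H](O[Cu])c1ccc(OCc2ccccc2)c(OCc2ccccc2)c1 | intermediate (not isolated)
12 | allyl (3R)-3-[3,4-bis(benzyloxy)phenyl]-3-{[(1S)-1-[3,4-bis(benzyloxy)phenyl]prop-2-en-1-yl]oxy}propanoate | C=CCOC(=O)C[C@H](c1ccc(OCc2ccccc2)c(OCc2ccccc2)c1)O[C@H](c1ccc(OCc2ccccc2)c(OCc2ccccc2)c1)C=C | intermediate
13 | (4R,6S,7Z)-4,6-bis[3,4-bis(benzyloxy)phenyl]-1,5-dioxacyclonon-7-en-2-one | O=C1C[C@H](c2ccc(OCc3ccccc3)c(OCc3ccccc3)c2)O[C@H](c2ccc(OCc3ccccc3)c(OCc3ccccc3)c2)/C=C\CO1 | intermediate (key-step precursor)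
14 | lithium enolate of 13 (ring O1 and C4 cis across C2=C3) | [Li]O/C1=C/[C@H](c2ccc(OCc3ccccc3)c(OCc3ccccc3)c2)O[C@H](c2ccc(OCc3ccccc3)c(OCc3ccccc3)c2)/C=C\CO1 | intermediate (not isolated)
15 | (4R,6S,7Z)-4,6-bis[3,4-bis(benzyloxy)phenyl]-2-(trimethylsilyloxy)-1,5-dioxacyclonona-2,7-diene (ring O1 and C4 cis across C2=C3) | C[Si](C)(C)O/C1=C/[C@H](c2ccc(OCc3ccccc3)c(OCc3ccccc3)c2)O[C@H](c2ccc(OCc3ccccc3)c(OCc3ccccc3)c2)/C=C\CO1 | intermediate (not isolated)
16 | trimethylsilyl (2R,3R,4S,5S)-2,5-bis[3,4-bis(benzyloxy)phenyl]-4-ethenyloxolane-3-carboxylate | C[Si](C)(C)OC(=O)[C@@H]1[C@H](C=C)[C@@H](c2ccc(OCc3ccccc3)c(OCc3ccccc3)c2)O[C@H]1c1ccc(OCc2ccccc2)c(OCc2ccccc2)c1 | intermediate (not isolated)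
17 | (2R,3R,4S,5S)-2,5-bis[3,4-bis(benzyloxy)phenyl]-4-ethenyloxolane-3-carboxylic acid (aryl groups cis; carboxyl and vinyl cis to each other, trans to the aryl groups) | OC(=O)[C@@H]1[C@H](C=C)[C@@H](c2ccc(OCc3ccccc3)c(OCc3ccccc3)c2)O[C@H]1c1ccc(OCc2ccccc2)c(OCc2ccccc2)c1 | intermediate (key-step product)
18 | 2,5-bis[3,4-bis(benzyloxy)phenyl]-4-(1,2-dihydroxyethyl)oxolane-3-carboxylic acid (ring configuration as in 17, side-chain carbinol as a mixture) | OC(=O)[C@@H]1[C@H](C(O)CO)[C@@H](c2ccc(OCc3ccccc3)c(OCc3ccccc3)c2)O[C@H]1c1ccc(OCc2ccccc2)c(OCc2ccccc2)c1 | intermediate (not isolated)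
19 | (2R,3R,4S,5S)-2,5-bis[3,4-bis(benzyloxy)phenyl]-4-formyloxolane-3-carboxylic acid | OC(=O)[C@@H]1[C@H](C=O)[C@@H](c2ccc(OCc3ccccc3)c(OCc3ccccc3)c2)O[C@H]1c1ccc(OCc2ccccc2)c(OCc2ccccc2)c1 | intermediate
20 | meso-[(2R,3S,4R,5S)-2,5-bis[3,4-bis(benzyloxy)phenyl]oxolane-3,4-diyl]dimethanol | OC[C@@H]1[C@H](CO)[C@@H](c2ccc(OCc3ccccc3)c(OCc3ccccc3)c2)O[C@H]1c1ccc(OCc2ccccc2)c(OCc2ccccc2)c1 | intermediate
21 | meso-[(2R,3S,4R,5S)-2,5-bis[3,4-bis(benzyloxy)phenyl]oxolane-3,4-diyl]bis(methylene) diacetate | CC(=O)OC[C@@H]1[C@H](COC(C)=O)[C@@H](c2ccc(OCc3ccccc3)c(OCc3ccccc3)c2)O[C@H]1c1ccc(OCc2ccccc2)c(OCc2ccccc2)c1 | intermediate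
22 | meso-[(2R,3S,4R,5S)-2,5-bis(3,4-dihydroxyphenyl)oxolane-3,4-diyl]bis(methylene) diacetate | CC(=O)OC[C@@H]1[C@H](COC(C)=O)[C@@H](c2ccc(O)c(O)c2)O[C@H]1c1ccc(O)c(O)c1 | target

**Step count and risks**

Total steps: 12. Longest linear sequence: 10 steps (3, 4, 5, 6, 7, 8, 9, 10, 11, 12).

Step 7. Intermolecular metathesis (oligomerisation) may outrun closure of the strained nine-membered ring, because the ester must adopt its disfavoured s-cis conformation for the ends to meet. The fallback sets out from 12 and closes the ring at the ester C–O bond instead of at the alkene: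
- The allyl ester would be removed with Pd(PPh3)4 (cat.) and morpholine in THF, giving (3R)-3-Ar-3-{[(1S)-1-Ar-prop-2-en-1-yl]oxy}propanoic acid F1.
- (Z)-Selective cross-metathesis of its vinyl group with (Z)-but-2-ene-1,4-diol over the dithiolate catalyst Ru(SIMes)(S2C6H2Cl2)(=CH-C6H4-2-OiPr) would give (3R)-3-Ar-3-{[(1S,2Z)-1-Ar-4-hydroxybut-2-en-1-yl]oxy}propanoic acid F2.
- Shiina macrolactonisation (2-methyl-6-nitrobenzoic anhydride, DMAP, CH2Cl2, slow addition, rt) would return to the route at 13.

Step 8. The enolate may open by expulsion of the ring oxygen before it is silylated, or the boat may form on both faces of the ring and erode the diastereoselectivity. The fallback sets out from 9 and introduces the two exocyclic carbons by carbonylation of a preformed dihydrofuran: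
- Iridium-catalysed allylic substitution of 9 with KHCO3 as the oxygen nucleophile and the antipodal (Ra,Rc,Rc) ligand would give (1R)-1-Ar-prop-2-en-1-ol F3.
- Its copper alkoxide would be etherified with a second portion of 9 under the conditions of step 6, giving meso-(1R,1'S)-bis(1-Ar-prop-2-en-1-yl) ether F4.
- Ring-closing metathesis with the second-generation Grubbs catalyst would give cis-(2R,5S)-2,5-di-Ar-2,5-dihydrofuran F5.
- syn-Bis(methoxycarbonylation) catalysed by divalent palladium (Pd(OCOCF3)2, an N,N'-diaryl-α-diimine ligand, 1,4-benzoquinone, CO, MeOH), on the face away from the aryl groups, would give dimethyl meso-(2R,3R,4S,5S)-2,5-di-Ar-oxolane-3,4-dicarboxylate F6.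
- LiAlH4 reduction would return to the route at 20.

Step 6. The metalated β-hydroxy ester may fragment by retro-aldol cleavage or dehydrate, and the iridium catalyst may ionise the allyl ester in competition with the carbonate. The fallback sets out from 4 and takes the nucleophile through the etherification at the alcohol oxidation level:
- LiBH4 in THF would give (1R)-1-Ar-propane-1,3-diol F7.
- Silylation of the primary hydroxyl (t-BuMe2SiCl, imidazole) would give (1R)-1-Ar-3-[(tert-butyldimethylsilyl)oxy]propan-1-ol F8.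
- Etherification with 9 under the conditions of step 6 would give tert-butyl{(3R)-3-Ar-3-{[(1S)-1-Ar-prop-2-en-1-yl]oxy}propoxy}dimethylsilane F9.
- Bu4NF would free (3R)-3-Ar-3-{[(1S)-1-Ar-prop-2-en-1-yl]oxy}propan-1-ol F10.
- Oxidation with TEMPO/PhI(OAc)2 in MeCN/H2O would give the acid F1 described under step 7, and allyl bromide with K2CO3 in DMF would return to the route at 12.

**Further compounds**

F1 | step 7 | (3R)-3-[3,4-bis(benzyloxy)phenyl]-3-{[(1S)-1-[3,4-bis(benzyloxy)phenyl]prop-2-en-1-yl]oxy}propanoic acid | OC(=O)C[C@H](c1ccc(OCc2ccccc2)c(OCc2ccccc2)c1)O[C@H](c1ccc(OCc2ccccc2)c(OCc2ccccc2)c1)C=C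
F2 | step 7 | (3R)-3-[3,4-bis(benzyloxy)phenyl]-3-{[(1S,2Z)-1-[3,4-bis(benzyloxy)phenyl]-4-hydroxybut-2-en-1-yl]oxy}propanoic acid | OC(=O)C[C@H](c1ccc(OCc2ccccc2)c(OCc2ccccc2)c1)O[C@H](c1ccc(OCc2ccccc2)c(OCc2ccccc2)c1)/C=C\CO
F3 | step 8 | (1R)-1-[3,4-bis(benzyloxy)phenyl]prop-2-en-1-ol | O[C@@H](c1ccc(OCc2ccccc2)c(OCc2ccccc2)c1)C=C
F4 | step 8 | meso-(1R,1'S)-bis{1-[3,4-bis(benzyloxy)phenyl]prop-2-en-1-yl} ether | C=C[C@H](c1ccc(OCc2ccccc2)c(OCc2ccccc2)c1)O[C@H](c1ccc(OCc2ccccc2)c(OCc2ccccc2)c1)C=C
F5 | step 8 | cis-(2R,5S)-2,5-bis[3,4-bis(benzyloxy)phenyl]-2,5-dihydrofuran | C1=C[C@H](c2ccc(OCc3ccccc3)c(OCc3ccccc3)c2)O[C@@H]1c1ccc(OCc2ccccc2)c(OCc2ccccc2)c1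
F6 | step 8 | dimethyl meso-(2R,3R,4S,5S)-2,5-bis[3,4-bis(benzyloxy)phenyl]oxolane-3,4-dicarboxylate | COC(=O)[C@@H]1[C@H](C(=O)OC)[C@@H](c2ccc(OCc3ccccc3)c(OCc3ccccc3)c2)O[C@H]1c1ccc(OCc2ccccc2)c(OCc2ccccc2)c1
F7 | step 6 | (1R)-1-[3,4-bis(benzyloxy)phenyl]propane-1,3-diol | OCC[C@@H](O)c1ccc(OCc2ccccc2)c(OCc2ccccc2)c1
F8 | step 6 | (1R)-1-[3,4-bis(benzyloxy)phenyl]-3-[(tert-butyldimethylsilyl)oxy]propan-1-ol | CC(C)(C)[Si](C)(C)OCC[C@@H](O)c1ccc(OCc2ccccc2)c(OCc2ccccc2)c1
F9 | step 6 | tert-butyl{(3R)-3-[3,4-bis(benzyloxy)phenyl]-3-{[(1S)-1-[3,4-bis(benzyloxy)phenyl]prop-2-en-1-yl]oxy}propoxy}dimethylsilane | CC(C)(C)[Si](C)(C)OCC[C@H](c1ccc(OCc2ccccc2)c(OCc2ccccc2)c1)O[C@H](c1ccc(OCc2ccccc2)c(OCc2ccccc2)c1)C=C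
F10 | step 6 | (3R)-3-[3,4-bis(benzyloxy)phenyl]-3-{[(1S)-1-[3,4-bis(benzyloxy)phenyl]prop-2-en-1-yl]oxy}propan-1-ol | OCC[C@H](c1ccc(OCc2ccccc2)c(OCc2ccccc2)c1)O[C@H](c1ccc(OCc2ccccc2)c(OCc2ccccc2)c1)C=C
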